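**Retrosynthetic overview**

1. Ring B is closed last by forming the C7–C8 bond: a C7 organosamarium, made from a primary iodide, adds 6-exo to the C8 methyl ketone (samarium Barbier reaction) and gives the target directly.
2. Enabling feature: on ring A the C5 arm (C6–C7–I) and the C10 arm (C9–C8=O) are cis, and the C4 gem-dimethyl group locks the chair. C7 and the C8 carbonyl are therefore held 1,6 to each other and meet in a chair transition state that fixes C8.
3. The C8 ketone comes from Tsuji–Wacker oxidation of a vinyl group on C9; the C11–C12 bond from copper-catalysed coupling of a C11 Grignard reagent with (2E,6E)-farnesyl bromide.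
4. C9 and C10 are set by an Ireland–Claisen rearrangement of a but-3-enoate of a cis-4-substituted isophorol; C5 by a Johnson–Claisen rearrangement of CBS-derived (S)-2,4,4-trimethylcyclohex-2-enol.
5. Ring order: ring A is bought as 2,4,4-trimethylcyclohex-2-enone; ring B is formed in the final step.

Key step: step 15

Remark: the SMILES encodes a cis-fused decalin (H at C5 and CH3 at C10 on the same face; (1R,2R,4aR,8aS)), and the route is built for exactly this isomer. Labdane-type locants are used in the text: ring A = C1–C5 and C10, ring B = C5–C10, C8 = carbinol carbon, C9 carries the side chain starting at C11.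

**Route**

Step 1
Reactants: 1 2,4,4-trimethylcyclohex-2-en-1-one
Product: 2 (1S)-2,4,4-trimethylcyclohex-2-en-1-ol
Conditions: (R)-2-methyl-CBS-oxazaborolidine (10 mol %), BH3·SMe2, THF, −20 °C; MeOH quench
Reagents that add atoms: none
Why: Corey–Bakshi–Shibata reduction, in which the catalyst treats the alkenyl flank as the large group and delivers hydride to one carbonyl face only, so the (R)-catalyst should give the (1S)-allylic alcohol by clean 1,2-reduction.

Step 2
Reactants: 2 (1S)-2,4,4-trimethylcyclohex-2-en-1-ol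
Product: 4 ethyl [(1R)-2,6,6-trimethylcyclohex-2-en-1-yl]acetate, via mixed ketene acetal 3 (not isolated)
Conditions: MeC(OEt)3 (excess), EtCO2H (cat.), 140 °C, EtOH distilled off
Reagents that add atoms: triethyl orthoacetate, CC(OCC)(OCC)OCC
Why: Johnson–Claisen rearrangement, whose suprafacial [3,3] shift transfers the carbinol chirality to the new C5–C6 bond (C5 = R) while the alkene moves to C1=C10.

Step 3
Reactants: 4 ethyl [(1R)-2,6,6-trimethylcyclohex-2-en-1-yl]acetate
Product: 5 2-[(1R)-2,6,6-trimethylcyclohex-2-en-1-yl]ethan-1-ol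
Conditions: LiAlH4, Et2O, 0 °C
Reagents that add atoms: none
Why: Hydride reduction of the ester to the primary alcohol, which should leave the isolated alkene and the C5 centre untouched.

Step 4
Reactants: 5 2-[(1R)-2,6,6-trimethylcyclohex-2-en-1-yl]ethan-1-ol
Product: 6 (6R)-6-(2-chloroethyl)-1,5,5-trimethylcyclohex-1-ene
Conditions: PPh3, CCl4, 60 °C
Reagents that add atoms: tetrachloromethane, ClC(Cl)(Cl)Cl
Why: Appel chlorination (SN2 at the primary carbinol); the chloride is a robust placeholder for the later iodide and should tolerate the oxidising, basic, hydridic and organomagnesium steps that follow.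

Step 5
Reactants: 6 (6R)-6-(2-chloroethyl)-1,5,5-trimethylcyclohex-1-ene
Product: 7 (4R)-4-(2-chloroethyl)-3,5,5-trimethylcyclohex-2-en-1-one
Conditions: CrO3, 3,5-dimethylpyrazole, CH2Cl2, −20 °C
Reagents that add atoms: chromium trioxide, O=[Cr](=O)=O
Why: Chromium-mediated allylic oxidation of the ring CH2 next to the trisubstituted alkene (the reactivity known for α-ionone-type rings) should give the enone without touching C5 or the chloride.

Step 6
Reactants: 7 (4R)-4-(2-chloroethyl)-3,5,5-trimethylcyclohex-2-en-1-one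
Product: 8 (1S,4R)-4-(2-chloroethyl)-3,5,5-trimethylcyclohex-2-en-1-ol
Conditions: (R)-2-methyl-CBS-oxazaborolidine (20 mol %), BH3·SMe2, THF, −30 °C; MeOH quench
Reagents that add atoms: none
Why: Corey–Bakshi–Shibata reduction under catalyst control should give the (1S)-carbinol, with the hydroxyl cis to the C5 arm, which is the face from which C9 must later be delivered.

Step 7
Reactants: 8 (1S,4R)-4-(2-chloroethyl)-3,5,5-trimethylcyclohex-2-en-1-ol; 9 but-3-enoic acid
Product: 10 (1S,4R)-4-(2-chloroethyl)-3,5,5-trimethylcyclohex-2-en-1-yl but-3-enoate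
Conditions: DCC, DMAP (cat.), CH2Cl2, −20 → 0 °C
Reagents that add atoms: none
Why: Steglich esterification proceeds with retention at the carbinol carbon, and the low temperature should limit isomerisation of the β,γ-unsaturated acyl group to the crotonate.

Step 8
Reactants: 10 (1S,4R)-4-(2-chloroethyl)-3,5,5-trimethylcyclohex-2-en-1-yl but-3-enoate
Product: 13 (2S)-2-[(1S,6R)-6-(2-chloroethyl)-1,5,5-trimethylcyclohex-2-en-1-yl]but-3-enoic acid, via silyl dienol ether 11 (not isolated), via trimethylsilyl ester 12 (not isolated)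
Conditions: LiN(i-Pr)2, THF–DMPU (4:1), −78 °C; Me3SiCl; −78 °C → rt, then 50 °C; 1 M HCl
Reagents that add atoms: none
Why: Ireland–Claisen rearrangement, which is suprafacial on the face of the C–O bond and so attaches C9 to C10 cis to the C5 arm (quaternary C10); because the axial C4 methyl group blocks the chair arrangement, the boat transition state with the vinyl group outside (cis to OSiMe3) and the C9 hydrogen under C5 should operate and fix C9.

Step 9
Reactants: 13 (2S)-2-[(1S,6R)-6-(2-chloroethyl)-1,5,5-trimethylcyclohex-2-en-1-yl]but-3-enoic acid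
Product: 14 (2S)-2-[(1S,6R)-6-(2-chloroethyl)-1,5,5-trimethylcyclohex-2-en-1-yl]but-3-en-1-ol
Conditions: LiAlH4, Et2O, 0 °C → rt
Reagents that add atoms: none
Why: Hydride reduction of the acid to the primary alcohol (C11), under which the alkenes and the primary chloride should be inert and after which C9 can no longer epimerise.

Step 10
Reactants: 14 (2S)-2-[(1S,6R)-6-(2-chloroethyl)-1,5,5-trimethylcyclohex-2-en-1-yl]but-3-en-1-ol
Product: 15 (3S)-4-bromo-3-[(1S,6R)-6-(2-chloroethyl)-1,5,5-trimethylcyclohex-2-en-1-yl]but-1-ene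
Conditions: CBr4, PPh3, CH2Cl2, 0 °C
Reagents that add atoms: tetrabromomethane, BrC(Br)(Br)Br
Why: Appel bromination (SN2 at the primary carbinol) should not touch the chloride or the alkenes.

Step 11
Reactants: 15 (3S)-4-bromo-3-[(1S,6R)-6-(2-chloroethyl)-1,5,5-trimethylcyclohex-2-en-1-yl]but-1-ene; 16 (2E,6E)-1-bromo-3,7,11-trimethyldodeca-2,6,10-triene
Product: 18 (3S,6E,10E)-3-[(1R,6R)-6-(2-chloroethyl)-1,5,5-trimethylcyclohex-2-en-1-yl]-7,11,15-trimethylhexadeca-1,6,10,14-tetraene, via Grignard reagent 17 (not isolated)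
Conditions: Mg, THF, 35 °C; then 16, Li2CuCl4 (5 mol %), THF, −20 → 0 °C
Reagents that add atoms: none
Why: Copper-catalysed cross-coupling of a primary Grignard reagent with a primary allylic bromide forms the C11–C12 bond by SN2 attack with retention of the E geometry; magnesium should insert into the C–Br bond only and leave the C–Cl bond.

Step 12
Reactants: 18 (3S,6E,10E)-3-[(1R,6R)-6-(2-chloroethyl)-1,5,5-trimethylcyclohex-2-en-1-yl]-7,11,15-trimethylhexadeca-1,6,10,14-tetraene
Product: 19 (3R,6E,10E)-3-[(1S,6R)-6-(2-chloroethyl)-1,5,5-trimethylcyclohex-2-en-1-yl]-7,11,15-trimethylhexadeca-6,10,14-trien-2-one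
Conditions: PdCl2 (10 mol %), CuCl, O2 (1 atm), DMF–H2O (7:1), rt
Reagents that add atoms: water, O
Why: Tsuji–Wacker oxidation is selective for the monosubstituted alkene and gives the methyl ketone (Markovnikov), while the ring alkene and the trisubstituted alkenes should react much more slowly.

Step 13
Reactants: 19 (3R,6E,10E)-3-[(1S,6R)-6-(2-chloroethyl)-1,5,5-trimethylcyclohex-2-en-1-yl]-7,11,15-trimethylhexadeca-6,10,14-trien-2-one
Product: 20 (3R,6E,10E)-3-[(1S,2R)-2-(2-chloroethyl)-1,3,3-trimethylcyclohexyl]-7,11,15-trimethylhexadeca-6,10,14-trien-2-one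
Conditions: H2 (1 atm), RhCl(PPh3)3 (10 mol %), benzene, rt
Reagents that add atoms: none
Why: Homogeneous hydrogenation with RhCl(PPh3)3 discriminates by alkene substitution, so the cis-disubstituted ring alkene should be saturated while the three trisubstituted alkenes, the ketone and the chloride remain.

Step 14
Reactants: 20 (3R,6E,10E)-3-[(1S,2R)-2-(2-chloroethyl)-1,3,3-trimethylcyclohexyl]-7,11,15-trimethylhexadeca-6,10,14-trien-2-one
Product: 21 (3R,6E,10E)-3-[(1S,2R)-2-(2-iodoethyl)-1,3,3-trimethylcyclohexyl]-7,11,15-trimethylhexadeca-6,10,14-trien-2-one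
Conditions: NaI, acetone, reflux
Reagents that add atoms: sodium iodide, [Na+].[I-]
Why: Finkelstein exchange (SN2) gives the primary iodide needed for fast single-electron reduction, under neutral conditions that should leave C9 (alpha to the ketone) unchanged.

Step 15
Reactants: 21 (3R,6E,10E)-3-[(1S,2R)-2-(2-iodoethyl)-1,3,3-trimethylcyclohexyl]-7,11,15-trimethylhexadeca-6,10,14-trien-2-one
Product: 24 (1R,2R,4aR,8aS)-2,5,5,8a-tetramethyl-1-[(3E,7E)-4,8,12-trimethyltrideca-3,7,11-trien-1-yl]decahydronaphthalen-2-ol, via alkylsamarium 22 (not isolated), via samarium alkoxide 23 (not isolated)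
Conditions: SmI2 (2.5 equiv), HMPA, THF, 0 °C → rt; aq. NH4Cl
Reagents that add atoms: none
Why: SmI2/HMPA reduces the primary C7–I bond by two single-electron transfers to a C7 alkylsamarium (via the C7 radical), which adds to the C8 ketone within the molecule, and aqueous work-up protonates the trivalent samarium alkoxide. The closest known reaction type is the samarium Barbier cyclisation of ω-iodoalkyl ketones to 1-alkylcyclohexanols. Ring B closes in the 6-exo-trig mode, the carbonyl oxygen staying outside the new ring. C8 is the only new stereocentre and is set by the chair-like transition state imposed by C5, C9 and C10: the C4 gem-dimethyl group allows only the conformer with C1 axial on the forming ring, so the C8 methyl group avoids the 1,3-diaxial clash with C1 by going equatorial and the oxygen goes axial, anti to the axial C9 chain (8R, hydroxyl cis to H-9). The step needs chemoselective reduction of C–I in the presence of the ketone and three trisubstituted alkenes, which the fast reduction of primary iodides by SmI2/HMPA and the absence of any alkene within 5- or 6-exo reach of C7 should secure, and it needs C9 to keep its configuration, which the neutral aprotic conditions should secure.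

**Compound list**

1 | 2,4,4-trimethylcyclohex-2-en-1-one | CC1=CC(C)(C)CCC1=O | starting material
2 | (1S)-2,4,4-trimethylcyclohex-2-en-1-ol | CC1=CC(C)(C)CC[C@@H]1O | intermediate
3 | (1S)-2,4,4-trimethylcyclohex-2-en-1-yl 1-ethoxyethenyl ether (mixed ketene acetal) | CC1=CC(C)(C)CC[C@@H]1OC(=C)OCC | intermediate
4 | ethyl [(1R)-2,6,6-trimethylcyclohex-2-en-1-yl]acetate | CC1=CCCC(C)(C)[C@H]1CC(=O)OCC | intermediate
5 | 2-[(1R)-2,6,6-trimethylcyclohex-2-en-1-yl]ethan-1-ol | CC1=CCCC(C)(C)[C@H]1CCO | intermediate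
6 | (6R)-6-(2-chloroethyl)-1,5,5-trimethylcyclohex-1-ene | CC1=CCCC(C)(C)[C@H]1CCCl | intermediate
7 | (4R)-4-(2-chloroethyl)-3,5,5-trimethylcyclohex-2-en-1-one | CC1=CC(=O)CC(C)(C)[C@H]1CCCl | intermediate
8 | (1S,4R)-4-(2-chloroethyl)-3,5,5-trimethylcyclohex-2-en-1-ol (hydroxyl cis to the chloroethyl arm) | CC1=C[C@@H](O)CC(C)(C)[C@H]1CCCl | intermediate
9 | but-3-enoic acid | C=CCC(=O)O | starting material
10 | (1S,4R)-4-(2-chloroethyl)-3,5,5-trimethylcyclohex-2-en-1-yl but-3-enoate | C=CCC(=O)O[C@@H]1C=C(C)[C@H](CCCl)C(C)(C)C1 | intermediate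
11 | (1S,4R)-4-(2-chloroethyl)-3,5,5-trimethylcyclohex-2-en-1-yl (1Z)-1-[(trimethylsilyl)oxy]buta-1,3-dien-1-yl ether (silyl dienol ether, vinyl cis to OSiMe3) | C=C/C=C(\O[Si](C)(C)C)O[C@@H]1C=C(C)[C@H](CCCl)C(C)(C)C1 | intermediate
12 | trimethylsilyl (2S)-2-[(1S,6R)-6-(2-chloroethyl)-1,5,5-trimethylcyclohex-2-en-1-yl]but-3-enoate | C=C[C@H](C(=O)O[Si](C)(C)C)[C@@]1(C)C=CCC(C)(C)[C@H]1CCCl | intermediate
13 | (2S)-2-[(1S,6R)-6-(2-chloroethyl)-1,5,5-trimethylcyclohex-2-en-1-yl]but-3-enoic acid | C=C[C@H](C(=O)O)[C@@]1(C)C=CCC(C)(C)[C@H]1CCCl | intermediate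
14 | (2S)-2-[(1S,6R)-6-(2-chloroethyl)-1,5,5-trimethylcyclohex-2-en-1-yl]but-3-en-1-ol | C=C[C@H](CO)[C@@]1(C)C=CCC(C)(C)[C@H]1CCCl | intermediate
15 | (3S)-4-bromo-3-[(1S,6R)-6-(2-chloroethyl)-1,5,5-trimethylcyclohex-2-en-1-yl]but-1-ene | C=C[C@H](CBr)[C@@]1(C)C=CCC(C)(C)[C@H]1CCCl | intermediate
16 | (2E,6E)-1-bromo-3,7,11-trimethyldodeca-2,6,10-triene ((2E,6E)-farnesyl bromide) | CC(C)=CCC/C(C)=C/CC/C(C)=C/CBr | starting material
17 | bromo{(2S)-2-[(1S,6R)-6-(2-chloroethyl)-1,5,5-trimethylcyclohex-2-en-1-yl]but-3-en-1-yl}magnesium (Grignard reagent of 15) | C=C[C@H](C[Mg]Br)[C@@]1(C)C=CCC(C)(C)[C@H]1CCCl | intermediate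
18 | (3S,6E,10E)-3-[(1R,6R)-6-(2-chloroethyl)-1,5,5-trimethylcyclohex-2-en-1-yl]-7,11,15-trimethylhexadeca-1,6,10,14-tetraene | CC(C)=CCC/C(C)=C/CC/C(C)=C/CC[C@@H](C=C)[C@@]1(C)C=CCC(C)(C)[C@H]1CCCl | intermediate
19 | (3R,6E,10E)-3-[(1S,6R)-6-(2-chloroethyl)-1,5,5-trimethylcyclohex-2-en-1-yl]-7,11,15-trimethylhexadeca-6,10,14-trien-2-one | CC(C)=CCC/C(C)=C/CC/C(C)=C/CC[C@@H](C(C)=O)[C@@]1(C)C=CCC(C)(C)[C@H]1CCCl | intermediate
20 | (3R,6E,10E)-3-[(1S,2R)-2-(2-chloroethyl)-1,3,3-trimethylcyclohexyl]-7,11,15-trimethylhexadeca-6,10,14-trien-2-one | CC(C)=CCC/C(C)=C/CC/C(C)=C/CC[C@@H](C(C)=O)[C@@]1(C)CCCC(C)(C)[C@H]1CCCl | intermediate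
21 | (3R,6E,10E)-3-[(1S,2R)-2-(2-iodoethyl)-1,3,3-trimethylcyclohexyl]-7,11,15-trimethylhexadeca-6,10,14-trien-2-one | CC(C)=CCC/C(C)=C/CC/C(C)=C/CC[C@@H](C(C)=O)[C@@]1(C)CCCC(C)(C)[C@H]1CCI | intermediate
22 | C7 alkylsamarium diiodide derived from 21 | CC(C)=CCC/C(C)=C/CC/C(C)=C/CC[C@@H](C(C)=O)[C@@]1(C)CCCC(C)(C)[C@H]1CC[Sm](I)I | intermediate
23 | diiodosamarium alkoxide of 24 | CC(C)=CCC/C(C)=C/CC/C(C)=C/CC[C@@H]1[C@@]2(C)CCCC(C)(C)[C@H]2CC[C@@]1(C)O[Sm](I)I | intermediate
24 | (1R,2R,4aR,8aS)-2,5,5,8a-tetramethyl-1-[(3E,7E)-4,8,12-trimethyltrideca-3,7,11-trien-1-yl]decahydronaphthalen-2-ol (CNP0389811.1) | CC(C)=CCC/C(C)=C/CC/C(C)=C/CC[C@@H]1[C@@]2(C)CCCC(C)(C)[C@H]2CC[C@@]1(C)O | target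

**Totals**

Total step count: 15. Longest linear sequence: 15 steps (1 → 24; compounds 9 and 16 are purchased).

**Steps most likely to fail**

Step 8 (Ireland–Claisen rearrangement). What may go wrong: the silyl dienol ether may form with the vinyl group on the wrong side, or the dienolate may be silylated at the γ-carbon or isomerise to the conjugated crotonate. The rearrangement at the crowded C10 may also be slow enough for the ketene acetal to decompose or to take another transition-state arrangement, which would erode control at C9. The fallback sets out from 8 and comes back at 13. It replaces the dienolate by a simple saturated ester enolate carrying a masked vinyl group. γ-Butyrolactone is opened with sodium benzeneselenolate (PhSeSePh, NaBH4, DMF, heat) to 4-(phenylselanyl)butanoic acid F1. Steglich esterification of 8 with this acid gives (1S,4R)-4-(2-chloroethyl)-3,5,5-trimethylcyclohex-2-en-1-yl 4-(phenylselanyl)butanoate F2. Its Ireland–Claisen rearrangement (LiN(i-Pr)2, THF–DMPU, Me3SiCl, then warming) should pass through the same boat arrangement with the selanylethyl group outside and give (2S)-2-[(1S,6R)-6-(2-chloroethyl)-1,5,5-trimethylcyclohex-2-en-1-yl]-4-(phenylselanyl)butanoic acid F3. Oxidation with H2O2 (THF, 0 °C → 40 °C) and syn-elimination of the selenoxide then unveil the vinyl group and return acid 13.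

Step 15 (key step). What may go wrong: protodeiodination or ketyl formation may outrun C–C bond formation, and facial discrimination at the C8 carbonyl may be insufficient. The fallback sets out from 21 and comes back at 24. It replaces the organosamarium addition by a ketyl–aldehyde coupling followed by deoxygenation. Kornblum oxidation of 21 (DMSO, NaHCO3, heat) gives {(1R,2S)-2,6,6-trimethyl-2-[(3R,6E,10E)-7,11,15-trimethyl-2-oxohexadeca-6,10,14-trien-3-yl]cyclohexyl}acetaldehyde F4. SmI2-mediated pinacol cyclisation (THF, t-BuOH, −78 °C) should give the chelation-controlled cis-diol, the 7α,8α-diol (1R,2S,3R,4aR,8aS)-2,5,5,8a-tetramethyl-1-[(3E,7E)-4,8,12-trimethyltrideca-3,7,11-trien-1-yl]decahydronaphthalene-2,3-diol F5. The secondary C7 hydroxyl is acylated selectively with phenyl chlorothionoformate (pyridine, DMAP) to the C7 O-phenyl thionocarbonate F6. Barton–McCombie deoxygenation (Bu3SnH, AIBN, toluene, 80 °C) then gives 24.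

Step 6 (second CBS reduction). What may go wrong: the catalyst-controlled delivery may be mismatched with the substrate's own facial bias (the axial C4 methyl group), giving poor facial selectivity, with conjugate reduction as a side path.

**Further compounds**

F1 | step 8 | 4-(phenylselanyl)butanoic acid | O=C(O)CCC[Se]c1ccccc1
F2 | step 8 | (1S,4R)-4-(2-chloroethyl)-3,5,5-trimethylcyclohex-2-en-1-yl 4-(phenylselanyl)butanoate | O=C(CCC[Se]c1ccccc1)O[C@@H]2C=C(C)[C@H](CCCl)C(C)(C)C2
F3 | step 8 | (2S)-2-[(1S,6R)-6-(2-chloroethyl)-1,5,5-trimethylcyclohex-2-en-1-yl]-4-(phenylselanyl)butanoic acid | OC(=O)[C@@H](CC[Se]c1ccccc1)[C@@]2(C)C=CCC(C)(C)[C@H]2CCCl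
F4 | step 15 | {(1R,2S)-2,6,6-trimethyl-2-[(3R,6E,10E)-7,11,15-trimethyl-2-oxohexadeca-6,10,14-trien-3-yl]cyclohexyl}acetaldehyde | CC(C)=CCC/C(C)=C/CC/C(C)=C/CC[C@@H](C(C)=O)[C@@]1(C)CCCC(C)(C)[C@H]1CC=O
F5 | step 15 | (1R,2S,3R,4aR,8aS)-2,5,5,8a-tetramethyl-1-[(3E,7E)-4,8,12-trimethyltrideca-3,7,11-trien-1-yl]decahydronaphthalene-2,3-diol (7α,8α-diol) | CC(C)=CCC/C(C)=C/CC/C(C)=C/CC[C@@H]1[C@@]2(C)CCCC(C)(C)[C@H]2C[C@@H](O)[C@@]1(C)O
F6 | step 15 | O-phenyl thionocarbonate of F5 at the C7 hydroxyl | CC(C)=CCC/C(C)=C/CC/C(C)=C/CC[C@@H]1[C@@]2(C)CCCC(C)(C)[C@H]2C[C@@H](OC(=S)Oc3ccccc3)[C@@]1(C)O
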